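The small charge in mM is the electrophile, 48 mM against 72.0 mM of nucleophile, so you start from its balance: with A its free amount, B free nucleophile and P target, the loss of A per unit of A, called g, equals k·B, and g therefore reads B.

| flask | electrophile | nucleophile | remark | time |
|---|---|---|---|---|
| beta | 48 mM | 72 mM | run made earlier |  |
| zeta | 32 mM | 72 mM | run made earlier |  |
| gamma | 72 mM | 72 mM | run made earlier |  |
| cedar | 48 mM | 72.0 mM | a closed flask charged with all of it at once and left for 40 h | 40 h |
| oak | 48 mM | 72.0 mM | one stirred flow tank at steady state, fed with the mixture as stated, mean residence time 200 h |  |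
| birch | 48 mM (fed, over 32.0 h) | 72.0 mM | all but electrophile at the start; electrophile goes in evenly over 32.0 h, the run ends at 40 h | 40 h |
| larch | 48 mM | 72.0 mM | one stirred flow tank at steady state, fed with the mixture as stated, mean residence time 40 h |  |

- beta (time / h: target / %): 2.00: 6; 6.00: 18; 12.0: 28; 15.0: 32; 25.0: 41; 30.0: 50; 40.0: 53
- zeta (time / h: target / %): 1.33: 3; 4.00: 10; 6.00: 18; 10.0: 24; 15.0: 35; 20.0: 43; 25.0: 49
- gamma (time / h: target / %): 1.33: 2; 4.00: 9; 6.00: 16; 10.0: 25; 15.0: 29; 20.0: 34; 25.0: 38

(standard deviation of a reading: 1.5 percentage points)

- the stated concentrations are those of everything mixed, before any reaction; amounts are the same in each set-up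
- what was read earlier has a scatter of 1.5 percentage points, one standard deviation
- the feed brings no volume worth counting
- the earlier runs were made in a closed, stirred flask

- the set-up with the highest amount of target at the outlet or at the end, in percent of the electrophile put in ("none" if the first two lie within 2 percentage points) (cedar / oak / birch / larch / none)
- amount of target at the outlet or at the end, in percent of the electrophile put in, cedar
- amount of target at the outlet or at the end, in percent of the electrophile put in, oak
- amount of target at the outlet or at the end, in percent of the electrophile put in, birch
- amount of target at the outlet or at the end, in percent of the electrophile put in, larch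

1. In the gamma run, g reads 0.0291 h⁻¹ over the first 6.00 h, but 0.0136 h⁻¹ between 15.0 h and 25.0 h.

2. Put B = 72 mM − n·P into both stretches, and the reading is n = 1.79 nucleophile lost per target. It carries scatter, and you take two. So the nucleophile reach R, the target at which free nucleophile comes to zero at two per target, is 36.0 mM, which is less than the electrophile charge C, and at two per target the limiting reagent is therefore the nucleophile, not the electrophile.

3. Fastest rung: the early stretch gives k = 4.80 × 10⁻⁴ mM⁻¹ h⁻¹, so the starting clock, the reciprocal of k times 72.0 mM, is 28.9 h, shorter than every later rung.

4. Next rung, 40 h: for cedar, dP/dt = 2·k·(C−P)·(R−P) integrates to 52.6%. For larch, the tank balance P = 2·k·τ·(C−P)·(R−P), with τ the mean residence time, gives 39.5%. Birch's electrophile stays 24.0 h on average, less than cedar's, so you put birch below cedar.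

5. Slowest rung: the late clock is 73.5 h, and oak's τ of 200 h is longer. The same balance gives 59.2%, so you name oak, above cedar and larch.

The forecast, holding that “the target is consumed by electrophile”, named cedar and gave 54% for cedar, 47% for oak, 42% for birch and 37% for larch, so it differs from your reckoning on oak.

The flask gives oak, with 58.6% for oak, above cedar at 52.6%, birch at 40.9% and larch at 39.5%.

    electrophile + nucleophile → acid set free + target (k = 0.480 M⁻¹ h⁻¹)
    nucleophile + acid set free ⇌ protonated nucleophile, settled at all times (K = 5000 M⁻¹)
    acid set free + target → side product (k = 0.310 M⁻¹ h⁻¹)

Each target sets free acid, and nucleophile takes it up as protonated nucleophile, 25.0 mM in cedar at 40.0 h. With R, oak's target leaves 15.7 mM of nucleophile, and its tank holds 15.5 mM. Birch read at 4.0 d stands at 64.1% target, so R leaves 14.5% of the nucleophile charge, and that flask holds 15.1%.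

The runs are calculated with made-up constants; noise was put on by code.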